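3 questions are asked: two orders about the charge of the autumn run, and the share of substrate left in the summer run at 5.2 h. I begin with the last.

| setting | autumn | noon | dusk | summer |
|---|---|---|---|---|
| substrate | 250 mM | 130 mM | 250 mM | 750 mM |
| partner | 275 mM | 155 mM | 830 mM | 275 mM |
| time |  |  |  | 5.2 h |

| run | time / h | [substrate] / mM |
|---|---|---|
| autumn run | 0.74 | 185 |
| autumn run | 1.5 | 156 |
| autumn run | 2.2 | 143 |
| autumn run | 3.0 | 128 |
| autumn run | 3.7 | 122 |
| autumn run | 4.5 | 134 |
| autumn run | 5.2 | 125 |
| noon run | 0.74 | 110 |
| noon run | 1.5 | 97 |
| noon run | 2.2 | 100 |
| noon run | 3.0 | 86 |
| noon run | 3.7 | 90 |
| noon run | 4.5 | 81 |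
| noon run | 5.2 | 79 |
| dusk run | 0.74 | 132 |
| dusk run | 1.5 | 93 |
| dusk run | 2.2 | 72 |
| dusk run | 3.0 | 68 |
| dusk run | 3.7 | 63 |
| dusk run | 4.5 | 52 |
| dusk run | 5.2 | 50 |

(readings scatter by 4 mM)

- Overall: substrate + partner -> product.
- Constant volume, constant temperature.
- "The second partner" is partner.
- An order is taken over about fifteen percent of the charge, up and down.

* the power of [partner] that the first rate follows, about the charge of the autumn run; measure it at two percent of substrate made into product
* the power of [substrate] that the first rate follows, about the charge of the autumn run; measure it at two percent of substrate made into product (one fixed amount of product, the same in the runs compared)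
* substrate in the summer run at 5.2 h, as a share of the substrate charged

The neighbour is the autumn run. It has the same partner charge, 275 mM, but substrate 250 mM against 750 mM in summer. In autumn the readings lie flat from 3.0 h, with a mean of 127 mM over the last 4. So 123 mM of substrate has turned. If partner went at one per substrate and by no other way, 152 mM of partner would remain, yet the autumn readings do not fall further. I read this as partner going down a second route that uses no substrate.

Let y be the partner yield, the substrate turned per partner charged. In autumn y is 0.446. In summer partner is the limiting reagent, with 275 mM against 750 mM, and y = 1 would leave 63.3% of the substrate.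

For the zero of my scale I take the statistical case. I suppose a partner molecule meets substrate or another partner in proportion to the charges, so the odds y/(1−y) equal the charge ratio, substrate over partner. The competition weight w is those odds divided by the charge ratio, and w = 1 is the even case. Autumn reads 0.887.

I carry that w to the summer run and assume that this run has stopped by 5.2 h. Its charge ratio is 2.73 against 0.909 in autumn, so its odds are 2.42 and its yield is 0.707, higher than in autumn. That turns 195 mM, leaving 74.0%. Autumn keeps 50.8%, a smaller share, because the same partner charge meets a smaller substrate charge.

The forecast gives 0.4 for partner, 1.3 for substrate and 72% left, holding that “the reaction is reversible”. My reckoning gives a different share by a different route.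

The simulation gives 70.0% left, with orders 0.82 in partner and 0.94 in substrate.

    substrate + partner ⇌ intermediate, settled at all times (1.360 M⁻¹)
    substrate + partner → product (1.476 M⁻¹ h⁻¹)
    2 partner → lost reagent (3.528 M⁻¹ h⁻¹)
    substrate + partner + product → 2 product (43.20 M⁻² h⁻¹)

The forecast's share stands within its margin, but its orders do not. Where two percent of the autumn substrate have turned, product forms at 140 mM h⁻¹ in the dusk run against 64 mM h⁻¹ in the autumn run, with the same substrate charge. In the summer run, 70.0% means 225 mM of substrate gone; counted as turned, that is a yield of 0.819 and a weight of 1.66, above the 0.887 read in the autumn run. In the dusk run, the last reading of 50 mM gives a yield of 0.241 and a weight of 1.05.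

(The earlier runs and the new flask were computed with constants of no real substance; noise was put on by code.)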